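Jc is the species to follow: each Jc ends as Jf or as Jg, and with 1.00 equiv of Jc, Jg in percent of the Ja charged equals the percentage of Jc that took the Jg path.

common to all: Jd 160 mM (held); time 1.5 min
- eta: Ja 0.41 M; Jc 1.00 equiv; everything together at the start at 20 °C, warmed to 40 °C at 40 s
- zeta: Ja 0.41 M; Jc 1.00 equiv (fed, over 40 s); all else is in the flask from the start; the feed brings no volume worth counting; temperature 40 °C
- theta: Ja 0.41 M (fed, over 40 s); Jc 1.00 equiv; all else is in the flask from the start; the feed brings no volume worth counting; temperature 40 °C
- alpha: Ja 0.41 M; Jc 1.00 equiv (fed, over 40 s); the addition at 20 °C, then warmed to 40 °C; the feed brings no volume worth counting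
- delta: Ja 0.41 M; Jc 1.00 equiv; everything together at the start; temperature 40 °C

    Ja + Jb ⇌ Je (K1 = 6.1 /M, k1 = 0.14 /M/s, Ea1 = 40.0 kJ/mol, ΔH1 = −45.0 kJ/mol)
    Jc + Jb → Jf (k2 = 0.20 /M/s, Ea2 = 38.0 kJ/mol)
    Ja + Jc → Jg (k3 = 0.060 /M/s, Ea3 = 61.0 kJ/mol)
    Jd ⇌ Jb, rate k4*(csat - [Jb]) (k4 = 3.9 /s, csat = 160 mM)
    (constants at 40 °C)

- at the start none of Jb is dissolved
- constants are those at 40 °C; use the activation energies and enthalpies for any other temperature

1. the flask that comes out highest in amount of Jg, in percent of the Ja charged; "all alike" if 1.5 percentage points covers them all (eta / zeta / theta / alpha / delta / all alike)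
2. amount of Jg at the end, in percent of the Ja charged, eta
3. amount of Jg at the end, in percent of the Ja charged, zeta
4. amount of Jg at the end, in percent of the Ja charged, theta
5. amount of Jg at the end, in percent of the Ja charged, alpha
6. amount of Jg at the end, in percent of the Ja charged, delta

Build delta first, the flask held at 40 °C with everything in at the start, one process at a time.

1. Freeze Jb. Transfer from the gas runs at 3.9 /s, far faster than the pseudo-first-order uptake by Ja and Jc at their charges, 0.139 /s. So take [Jb] as c*, the saturation value 160 mM.

2. Add the Ja + Jb step. With Jb frozen, Je over Ja tends to 0.976, so free Ja falls towards 50.6% of its charge, with a relaxation half-life of 15.3 s.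

3. Add the Jc + Jb step, with constant kF. By itself it gives Jc a half-life of 21.7 s, well inside the 1.5 min run.

4. Add the Ja + Jc step, with constant kG. Jc now divides between the two paths, and the selectivity factor I carry is the Jg share, φ = kG[Ja]/(kG[Ja] + kF c*). With Ja at its charge, φ is 43.5%, and with Ja relaxed to the free level of step 2 it is 28.0%. The times 15.3 s and 21.7 s differ by a factor of 1.42, so I take Jc to react away while Ja relaxes, and I commit delta to the middle of that bracket, 35.7%.

5. Now the other flasks. In zeta the feed lasts 40 s, longer than the relaxation, so I expect the fed Jc to meet Ja near its relaxed level, with φ near 28.0%. In theta the same feed time is longer than the Jc half-life, so I expect Jc to react away with Jb while Ja is still low, and I put theta under the bracket. In eta and alpha the cold start counts against Jg, since the Ja + Jc step has the higher activation energy, 61.0 kJ/mol against 38.0 kJ/mol. I put both below delta without reckoning how far, and the order among zeta, eta and alpha stays open.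

The forecast also named delta, with 31% there, below my 35.7%, and gave 30% for zeta, 25% for eta, 25.5% for alpha and 18.5% for theta, reasoning that “feeding Ja starves the Ja + Jc step while Jc burns off”.

The flasks give delta as highest: delta 32.1%, zeta 26.9%, eta 25.3%, alpha 25.1%, theta 19.2%.

In delta the Jg share of the Jc spent comes to 32.8%, inside the bracket from 28.0% to 43.5%. At 1.50 min delta uses Jc 3.8 times as fast by the Jb path as by the Ja path, a running φ of 20.8%, with free Ja at 34.4% of its charge. For a neighbour of delta charged with 0.400 equiv of Jc, the bracket scaled to that charge runs from 11.2% to 17.4%, and that neighbour ends at 14.0%.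

(The rate constants were drawn at random within sensible limits.)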